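**My commitment.** I commit to one number for this flask: the end ratio of side product A to target.

| flask | solid substrate | remark | time |
|---|---|---|---|
| elm | 0.070 M | run made earlier |  |
| alder | 0.11 M | run made earlier |  |
| flask | 0.050 M |  | 4.0 d |

| run | time / d | side product A / % | target / % |
|---|---|---|---|
| elm | 0.625 | 29 | 27 |
| elm | 1.25 | 45 | 40 |
| elm | 1.67 | 44 | 41 |
| elm | 2.50 | 47 | 43 |
| elm | 3.00 | 44 | 42 |
| elm | 4.00 | 45 | 42 |
| alder | 0.208 | 2 | 5 |
| alder | 0.625 | 18 | 21 |
| alder | 1.04 | 34 | 28 |
| alder | 1.67 | 44 | 42 |
| alder | 2.50 | 46 | 44 |
| alder | 3.00 | 44 | 38 |
| alder | 4.00 | 45 | 44 |

(each reading ± 2 percentage points)

- ratio of side product A to target at 1.5 h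
- ratio of side product A to target at 4.0 d

- solid, in amounts per volume of the solution: solid substrate
- the numbers in the tables scatter by 2 percentage points (one standard deviation)
- at the start none of the solid substrate is in solution

**End split.** From 2.50 d on, both runs read level, but for the alder reading of 38 % of target at 3.00 d. Summed over those readings, elm gives 1.07 and alder 1.07, though alder holds 1.57 times the charge of elm. Their mean, 1.07, is the end split: side product A per target once both have stopped climbing, a selectivity factor read from the runs. The flask holds less solid substrate than alder, and its 4.0 d lies past the 1.67 d at which alder already reads level, so I put the end split on its late ratio.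

**Bench rule.** The rule of thumb carries a plateau ratio back to every earlier moment, which is fair for two parallel routes of the same order. With the other route direct, a step in front of target puts the early ratio above the end split, and a step in front of side product A puts it below. The early time is 0.300 of the earliest alder time, and the alder reading there, 2 % of side product A, stands against a scatter of 2 percentage points. So I leave the early ratio unread.

**The forecast.** It says 0.5 early, on this ground: "This suggests A may lag target, perhaps forming through an intermediate", and 1.07 late. Its late value matches my end split; unlike me, it names an early number.

**The result.** The flask gives 1.82 early, 3.64 times the forecast, and 1.10 late, where I had put the end split of 1.07, a reading that carries the scatter of its runs.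

    starting material → side product A (k = 0.420 h⁻¹)
    starting material → intermediate (k = 0.410 h⁻¹)
    intermediate → side product B (k = 0.140 h⁻¹)
    intermediate → target (k = 2.00 h⁻¹)
    solid substrate ⇌ starting material, rate k5*(cs5 - [starting material]) while solid is left; crystals form when [starting material] > cs5 (solubility = 26.0 mM, k = 0.150 h⁻¹)
    2 starting material → homo dimer (k = 11.0 M⁻¹ h⁻¹)

**Neighbour flask.** In this scheme side product A comes straight from starting material, while target stands one step further on, behind intermediate. The neighbour flask, charged with 0.030 M of solid substrate, gets the same end split of 1.07 from me. It reads 1.10 at 4.00 d, with side product A at 46.6 % and target at 42.5 % of its charge. Its ratio at 1.5 h is 1.82, higher than its end ratio.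

(The earlier runs and the new flask were generated by integration for an exercise, and the scatter is random.)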